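## Retrosynthetic overview

1. **Feature.** In germacrane numbering, C3 (dienone carbonyl) and C8 (tiglate carbinol) face each other 1,6 across the ten-membered ring, and both ring olefins (C1=C2, C4=C5) are cis. An added C3–C8 bond therefore folds the macrocycle into a cis-decalin of two cyclohexenes. Ring A is C3–C8 carrying C15 and C11–C13, which is the carvone skeleton. Ring B is C3, C2, C1, C10, C9, C8.
2. **Endgame.** The disconnections are the O6–C12 lactone (oxidative lactonisation of the 6,12-diol), the O8 tiglate, and C8–H (hydride carried from O10 to a C8 ketone).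
3. **Key disconnection.** The ten-membered ring arises by oxidative scission of the C3–C8 bond of a ring-fusion cis-diol.
4. **Decalin.** C14 comes from MeLi on the bicyclic C10 enone, C1=C2 from ring-closing metathesis, and C1 and C2 from one double vinylation (C3 ketone plus C10 Weinreb amide). C9–C10 comes from alkylation of the 8-silyloxy enolate. O12, O8 and O6 come from ene-type, enolate and dienol-ether oxidations of (S)-carvone.
5. **Ring order.** Ring A (bought with carvone), ring B (step 10), ten-membered ring by merger of A and B (step 16), lactone (step 20).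

Key step: step 16

**Remark (convention and assumption).** Germacrane numbering is used for every compound. α is the face of ring A (later of the ten-membered ring) that carries C11 on C7, and β is the other face. The target is 6α-O, 7α-C11, 8α-O, 10β-OH, that is 6S,7R,8R,10R. C3 and C8 of the decalin become carbonyl carbons, so their configuration is free. It is deliberately made cis (3α-OH, 8α-OH), because only a cis diol can chelate lead. Ketone 14 is assumed to react from the half-chair with C11, C9 and O6 equatorial and O8 axial.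

## Route

Step 1
Reactants: 1 (S)-carvone
Product: 2 (S)-12-chlorocarvone [5-(3-chloroprop-1-en-2-yl)-2-methylcyclohex-2-enone]
Conditions: Ca(OCl)2, solid CO2, CH2Cl2/H2O, 0 °C
Reagents that add atoms: calcium hypochlorite [Ca+2].[O-]Cl.[O-]Cl
Why: Ene-type allylic chlorination by HOCl should touch only the electron-rich isopropenyl olefin (the enone olefin is deactivated) and give the 2-(chloromethyl)allyl unit without affecting C7.

Step 2
Reactants: 2 (S)-12-chlorocarvone
Product: 4 (S)-12-hydroxycarvone, via allylic acetate 3 (not isolated)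
Conditions: KOAc, n-Bu4NI (cat.), DMF, 60 °C; then MeOH, K2CO3 (cat.), 0 °C to rt
Reagents that add atoms: potassium acetate CC(=O)[O-].[K+]
Why: SN2 displacement of the primary allylic chloride by acetate, followed by base-catalysed transesterification, should deliver the allylic alcohol under conditions the enone tolerates.

Step 3
Reactants: 4 (S)-12-hydroxycarvone
Product: 5 12-O-TBS-carvone
Conditions: TBSCl, imidazole, DMF, rt
Reagents that add atoms: tert-butyldimethylsilyl chloride CC(C)(C)[Si](C)(C)Cl
Why: Standard imidazole-promoted silylation masks the primary alcohol for the enolate and organometallic steps.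

Step 4
Reactants: 5 12-O-TBS-carvone
Product: 7 8β-hydroxy ketone (OH trans to C11), via lithium dienolate 6 (not isolated)
Conditions: LiN(i-Pr)2, THF, −78 °C; then 2-(phenylsulfonyl)-3-phenyloxaziridine, −78 °C
Reagents that add atoms: 2-(phenylsulfonyl)-3-phenyloxaziridine O=S(=O)(N1OC1c1ccccc1)c1ccccc1
Why: Kinetic α'-deprotonation followed by Davis oxaziridine hydroxylation should place oxygen on C8 anti to the C7 side chain, and this centre is re-enolised in step 6, so its configuration is provisional.

Step 5
Reactants: 7 8β-hydroxy ketone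
Product: 8 8β,12-bis-O-TBS ketone
Conditions: TBSCl, imidazole, DMF, 40 °C
Reagents that add atoms: tert-butyldimethylsilyl chloride CC(C)(C)[Si](C)(C)Cl
Why: Silylation of the secondary α-ketol installs a bulky, non-chelating group on O8 that later steers the additions at C3 and C6.

Step 6
Reactants: 8 8β,12-bis-O-TBS ketone; 9 2-bromo-N-methoxy-N-methylacetamide
Product: 11 C8-quaternary keto Weinreb amide (8α-OTBS; C9 β), via lithium enolate 10 (not isolated)
Conditions: LiN(i-Pr)2, THF/DMPU, −78 °C; then 9, −78 to −20 °C
Reagents that add atoms: 9 2-bromo-N-methoxy-N-methylacetamide CON(C)C(=O)CBr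
Why: In this enolate alkylation the only α-proton left (C8–H) is removed, and the activated α-bromo amide should attack the tetrasubstituted enolate on the β face, anti to the C7 side chain, which sets the quaternary C8 with C9 β and O8 α.

Step 7
Reactants: 11 C8-quaternary keto Weinreb amide
Product: 12 C3 TBS dienol ether (C3=C4 and C5=C6)
Conditions: TBSOTf, Et3N, CH2Cl2, 0 °C
Reagents that add atoms: tert-butyldimethylsilyl triflate CC(C)(C)[Si](C)(C)OS(=O)(=O)C(F)(F)F
Why: Under soft enolisation with silyl triflate and amine, the O-silylated enone can lose only the γ-proton at C6 because C8 is quaternary, which should give the linear dienol ether.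

Step 8
Reactants: 12 C3 TBS dienol ether
Product: 14 6β-hydroxy enone, via 5β,6β-epoxide 13 (not isolated)
Conditions: mCPBA, CH2Cl2/aq. NaH2PO4–Na2HPO4 (pH 7), 0 °C
Reagents that add atoms: 3-chloroperbenzoic acid O=C(OO)c1cccc(Cl)c1
Why: In this vinylogous Rubottom oxidation the peracid should attack the unhindered, electron-rich C5=C6 terminus from the β face (anti to C11 and to the 8α-silyloxy group), the epoxide opens with loss of silicon to the γ-hydroxy enone, and the C6 configuration is provisional because it is reset in steps 12 and 13.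

Step 9
Reactants: 14 6β-hydroxy enone; 15 vinylmagnesium bromide
Product: 16 3β-vinyl-3α-carbinol bearing the C10 vinyl ketone
Conditions: CH2=CHMgBr (excess), CeCl3, THF, −78 to 0 °C; poured into cold aq. NaH2PO4
Reagents that add atoms: 15 vinylmagnesium bromide C=C[Mg]Br
Why: This step combines a 1,2-addition with a Weinreb ketone synthesis, in which the amide stops at the vinyl ketone and the C3 carbonyl should be attacked axially from the β face, anti to the axial 8α-silyloxy group (polar Felkin–Anh), so that C2 is cis to C9 and O3 cis to O8.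

Step 10
Reactants: 16 3β-vinyl-3α-carbinol bearing the C10 vinyl ketone
Product: 17 cis-fused bicyclic C10 enone (ring B closed; C1=C2)
Conditions: second-generation Grubbs catalyst RuCl2(=CHPh)(PCy3)(SIMes) (5 mol %), CH2Cl2, 40 °C
Reagents that add atoms: none
Why: Ring-closing metathesis of the two monosubstituted vinyl groups, cis on ring A, should close the six-membered ring B with a necessarily cis C1=C2, while the trisubstituted C4=C5 and 1,1-disubstituted C11=C13 olefins are too hindered to compete.

Step 11
Reactants: 17 cis-fused bicyclic C10 enone; 18 methyllithium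
Product: 19 10β-hydroxy-10α-methyl decalin (free 3α-, 6β- and 10β-OH)
Conditions: MeLi (excess), THF/Et2O, −78 °C
Reagents that add atoms: 18 methyllithium [Li]C
Why: In this 1,2-addition of an organolithium to an enone on the rigid cis-decalin, ring A (C7 axial on ring B) covers the β face of C10, so methyl should enter from the convex α face and set C10 as 10α-Me, 10β-OH.

Step 12
Reactants: 19 10β-hydroxy-10α-methyl decalin
Product: 20 C6 enone
Conditions: MnO2, CH2Cl2, rt
Reagents that add atoms: none
Why: Allylic oxidation with MnO2 can affect only the one secondary allylic carbinol, since the tertiary carbinols cannot be oxidised and the vicinal pair is still masked at O8, so no glycol cleavage occurs.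

Step 13
Reactants: 20 C6 enone
Product: 21 6α-alcohol (OH cis to C11)
Conditions: NaBH4, CeCl3·7H2O, MeOH, −78 °C
Reagents that add atoms: none
Why: In this Luche 1,2-reduction the axial 8α-OTBS group is syn-axial to the α trajectory at C6 and C11 flanks it, so hydride should arrive from the β face and set the 6α-carbinol.

Step 14
Reactants: 21 6α-alcohol
Product: 22 3α,6α,8α,10β,12-pentaol
Conditions: n-Bu4NF, THF, rt to 45 °C
Reagents that add atoms: none
Why: Fluoride-induced desilylation frees O8 and O12 at a stage where no carbonyl group is present, so the basicity of the reagent is harmless.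

Step 15
Reactants: 22 pentaol
Product: 23 ring-fusion 3α,8α-diol with free 10β-OH and 6α,12-bis-OTBS
Conditions: TBSCl (2.3 equiv), imidazole, DMAP (cat.), DMF, rt
Reagents that add atoms: tert-butyldimethylsilyl chloride CC(C)(C)[Si](C)(C)Cl
Why: This silylation differentiates by steric demand, so the primary O12 and secondary O6 hydroxyls should react while the three tertiary hydroxyls stay free.

Step 16
Reactants: 23 ring-fusion 3α,8α-diol
Product: 25 ten-membered (1Z,4Z)-C3 dienone with C8 ketone, via cyclic lead diester 24 (not isolated)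
Conditions: Pb(OAc)4 (1.1 equiv), solid NaHCO3, CH2Cl2, −20 to 0 °C; filtration through Celite, wash with aq. NaH2PO4–Na2HPO4 (pH 7)
Reagents that add atoms: none
Why: Both ring-fusion hydroxyls, cis and gauche on the cis-decalin, exchange for acetate on tetravalent lead to give the five-membered cyclic diester 24, which collapses in a two-electron fragmentation that breaks C3–C8, forms C3=O and C8=O and releases divalent lead. The closest known reaction type is the Criegee glycol cleavage of decalin-9,10-diols to cyclodecane-1,6-diones. The ten-membered ring is not closed by bond formation but appears because the bond shared by rings A and B is removed (ring merger), so no cyclisation entropy or transannular strain has to be overcome in a bond-forming event and both olefins keep the cis geometry they had in their cyclohexenes. No stereocentre is created: C3 and C8 become trigonal, while C6, C7 and C10 are not touched. The step needs chemoselectivity for the 1,2-diol over the isolated C10 carbinol and three olefins, which is secured because only the vicinal pair can chelate lead and glycol cleavage at or below 0 °C is much faster than alkoxy-radical or olefin chemistry of Pb(OAc)4. Solid NaHCO3 and a neutral work-up should keep C7 (α to C8=O and allylic) and the C8–C10 aldol unit intact.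

Step 17
Reactants: 25 ten-membered dienone with C8 ketone
Product: 27 8α-alcohol (1,3-anti to 10β-OH), via O10-bound diacetoxyborohydride 26 (not isolated)
Conditions: Me4NBH(OAc)3, MeCN/AcOH, −30 °C; aq. sodium potassium tartrate
Reagents that add atoms: none
Why: In this Evans–Saksena directed reduction, acetate exchange ties boron to O10 and hydride should pass through a chair-like six-membered transition state to the β face of C8, giving the anti 8α,10β-diol, while the C3 dienone, reachable only through a larger ring, is left alone.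

Step 18
Reactants: 27 8α-alcohol; 28 tiglic acid
Product: 30 8-O-tiglate, via mixed anhydride 29 (not isolated)
Conditions: 28, 2,4,6-trichlorobenzoyl chloride, Et3N, toluene, rt; then 27, DMAP, rt
Reagents that add atoms: 28 tiglic acid C/C=C(\C)C(=O)O
Why: Yamaguchi esterification should acylate only the secondary C8 hydroxyl because the tertiary C10 hydroxyl is too hindered, and the E geometry of the tiglate is the stable one.

Step 19
Reactants: 30 8-O-tiglate
Product: 31 6,12-diol
Conditions: HF·pyridine, pyridine, THF, 0 °C to rt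
Reagents that add atoms: none
Why: Buffered fluoride desilylation avoids base (no retro-aldol, no acyl migration) and strong acid, so that any hemiketal between the freed 6-OH and the C3 ketone stays reversible.

Step 20
Reactants: 31 6,12-diol
Product: 34 target CNP0135074.2, via hydroxy enal 32 (not isolated), via lactol 33 (not isolated)
Conditions: TEMPO (cat.), PhI(OAc)2 (2.5 equiv), CH2Cl2, rt
Reagents that add atoms: none
Why: In this oxoammonium-mediated oxidative lactonisation the primary allylic alcohol is oxidised first, the cis-disposed 6α-OH adds to the enal, and the lactol is oxidised on to the α-methylene-γ-lactone, whose cis ring fusion is already fixed by C6 and C7.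

## Compound list

1 | (S)-carvone | CC1=CC[C@@H](CC1=O)C(=C)C | starting material
2 | (S)-12-chlorocarvone | CC1=CC[C@@H](CC1=O)C(=C)CCl | intermediate
3 | (S)-12-acetoxycarvone | CC1=CC[C@@H](CC1=O)C(=C)COC(C)=O | intermediate
4 | (S)-12-hydroxycarvone | CC1=CC[C@@H](CC1=O)C(=C)CO | intermediate
5 | 12-O-TBS-carvone | CC1=CC[C@@H](CC1=O)C(=C)CO[Si](C)(C)C(C)(C)C | intermediate
6 | lithium C3=C8 cross-conjugated dienolate of 5 | CC1=CC[C@@H](C=C1O[Li])C(=C)CO[Si](C)(C)C(C)(C)C | intermediate
7 | 8β-hydroxy ketone (OH trans to C11) | CC1=CC[C@@H]([C@@H](O)C1=O)C(=C)CO[Si](C)(C)C(C)(C)C | intermediate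
8 | 8β,12-bis-O-TBS ketone | CC1=CC[C@@H]([C@@H](O[Si](C)(C)C(C)(C)C)C1=O)C(=C)CO[Si](C)(C)C(C)(C)C | intermediate
9 | 2-bromo-N-methoxy-N-methylacetamide | CON(C)C(=O)CBr | starting material
10 | lithium C3=C8 enolate of 8 | CC1=CC[C@@H](C(O[Si](C)(C)C(C)(C)C)=C1O[Li])C(=C)CO[Si](C)(C)C(C)(C)C | intermediate
11 | C8-quaternary keto Weinreb amide (8α-OTBS, C9 β) | CC1=CC[C@@H]([C@@](O[Si](C)(C)C(C)(C)C)(CC(=O)N(C)OC)C1=O)C(=C)CO[Si](C)(C)C(C)(C)C | intermediate
12 | C3 TBS dienol ether (C3=C4, C5=C6) | CC1=C(O[Si](C)(C)C(C)(C)C)[C@](O[Si](C)(C)C(C)(C)C)(CC(=O)N(C)OC)[C@H](C=C1)C(=C)CO[Si](C)(C)C(C)(C)C | intermediate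
13 | 5β,6β-epoxide of 12 | CC1=C(O[Si](C)(C)C(C)(C)C)[C@](O[Si](C)(C)C(C)(C)C)(CC(=O)N(C)OC)[C@H]([C@@H]2O[C@H]12)C(=C)CO[Si](C)(C)C(C)(C)C | intermediate
14 | 6β-hydroxy enone | CC1=C[C@@H](O)[C@@H]([C@@](O[Si](C)(C)C(C)(C)C)(CC(=O)N(C)OC)C1=O)C(=C)CO[Si](C)(C)C(C)(C)C | intermediate
15 | vinylmagnesium bromide | C=C[Mg]Br | starting material
16 | 3β-vinyl-3α-carbinol with C10 vinyl ketone | CC1=C[C@@H](O)[C@@H]([C@@](O[Si](C)(C)C(C)(C)C)(CC(=O)C=C)[C@@]1(O)C=C)C(=C)CO[Si](C)(C)C(C)(C)C | intermediate
17 | cis-fused bicyclic C10 enone (3α-OH, 6β-OH, 8α-OTBS) | O=C1C[C@]2(O[Si](C)(C)C(C)(C)C)[C@@H](C(=C)CO[Si](C)(C)C(C)(C)C)[C@H](O)C=C(C)[C@]2(O)C=C1 | intermediate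
18 | methyllithium | [Li]C | starting material
19 | 10β-hydroxy-10α-methyl decalin (3α-OH, 6β-OH, 8α-OTBS) | C[C@@]1(O)C[C@]2(O[Si](C)(C)C(C)(C)C)[C@@H](C(=C)CO[Si](C)(C)C(C)(C)C)[C@H](O)C=C(C)[C@]2(O)C=C1 | intermediate
20 | C6 enone | C[C@@]1(O)C[C@]2(O[Si](C)(C)C(C)(C)C)[C@@H](C(=C)CO[Si](C)(C)C(C)(C)C)C(=O)C=C(C)[C@]2(O)C=C1 | intermediate
21 | 6α-alcohol | C[C@@]1(O)C[C@]2(O[Si](C)(C)C(C)(C)C)[C@@H](C(=C)CO[Si](C)(C)C(C)(C)C)[C@@H](O)C=C(C)[C@]2(O)C=C1 | intermediate
22 | 3α,6α,8α,10β,12-pentaol | C[C@@]1(O)C[C@]2(O)[C@@H](C(=C)CO)[C@@H](O)C=C(C)[C@]2(O)C=C1 | intermediate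
23 | ring-fusion 3α,8α-diol, 10β-OH free, 6α,12-bis-OTBS (key-step precursor) | C[C@@]1(O)C[C@]2(O)[C@@H](C(=C)CO[Si](C)(C)C(C)(C)C)[C@@H](O[Si](C)(C)C(C)(C)C)C=C(C)[C@]2(O)C=C1 | intermediate
24 | cyclic O3,O8 lead diester (diacetate) | C[C@@]1(O)C[C@]2(O[Pb]3(OC(C)=O)OC(C)=O)[C@@H](C(=C)CO[Si](C)(C)C(C)(C)C)[C@@H](O[Si](C)(C)C(C)(C)C)C=C(C)[C@]2(O3)C=C1 | intermediate
25 | ten-membered (1Z,4Z)-C3 dienone with C8 ketone (key-step product) | C=C(CO[Si](C)(C)C(C)(C)C)[C@H]1[C@@H](O[Si](C)(C)C(C)(C)C)/C=C(/C)C(=O)/C=C\[C@](C)(O)CC1=O | intermediate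
26 | O10-bound diacetoxyborohydride, tetramethylammonium salt | C=C(CO[Si](C)(C)C(C)(C)C)[C@H]1[C@@H](O[Si](C)(C)C(C)(C)C)/C=C(/C)C(=O)/C=C\[C@](C)(O[BH-](OC(C)=O)OC(C)=O)CC1=O.C[N+](C)(C)C | intermediate
27 | 8α-alcohol (anti to 10β-OH) | C=C(CO[Si](C)(C)C(C)(C)C)[C@H]1[C@@H](O[Si](C)(C)C(C)(C)C)/C=C(/C)C(=O)/C=C\[C@](C)(O)C[C@H]1O | intermediate
28 | tiglic acid | C/C=C(\C)C(=O)O | starting material
29 | tiglic 2,4,6-trichlorobenzoic mixed anhydride | C/C=C(\C)C(=O)OC(=O)c1c(Cl)cc(Cl)cc1Cl | intermediate
30 | 8-O-tiglate, 6α,12-bis-OTBS | C=C(CO[Si](C)(C)C(C)(C)C)[C@H]1[C@@H](O[Si](C)(C)C(C)(C)C)/C=C(/C)C(=O)/C=C\[C@](C)(O)C[C@H]1OC(=O)/C(C)=C/C | intermediate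
31 | 6,12-diol | C=C(CO)[C@H]1[C@@H](O)/C=C(/C)C(=O)/C=C\[C@](C)(O)C[C@H]1OC(=O)/C(C)=C/C | intermediate
32 | 6-hydroxy C12 enal | C=C(C=O)[C@H]1[C@@H](O)/C=C(/C)C(=O)/C=C\[C@](C)(O)C[C@H]1OC(=O)/C(C)=C/C | intermediate
33 | C12 lactol (C12 epimers) | C=C1C(O)O[C@H]2/C=C(/C)C(=O)/C=C\[C@](C)(O)C[C@@H](OC(=O)/C(C)=C/C)[C@@H]12 | intermediate
34 | CNP0135074.2 (6S,7R,8R,10R) | C=C1C(=O)O[C@H]2/C=C(/C)C(=O)/C=C\[C@](C)(O)C[C@@H](OC(=O)/C(C)=C/C)[C@@H]12 | target

## Step count and risks

Total step count: 20. Longest linear sequence: 20 steps, from 1 to 34.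

**Risk 1, step 16.**
- What may go wrong: exchange of the crowded ditertiary diol onto lead may be slow. Once the C8 ketone is free, the β-hydroxy ketone unit C8–C9–C10 may open by retro-aldol cleavage. C7 may also epimerise, or its olefin may slip into conjugation, during isolation.
- Fallback: it sets out from 23. The least hindered tertiary hydroxyl (O10) is silylated with Et3SiOTf and 2,6-lutidine at −78 °C to give the 10-O-triethylsilyl diol F1. The same lead cleavage is run on F1 and gives the 10-O-triethylsilyl diketone F2, which has no free aldol hydroxyl and should tolerate purification.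
- Rejoining: the triethylsilyl group is taken off with HF·pyridine in MeCN at −20 °C directly before the reduction. The route is rejoined at 25, which is then used in solution for step 17 without isolation.

**Risk 2, step 17.**
- What may go wrong: the conformation of the macrocycle, rather than the chair-like transition state, may decide the face of hydride delivery. This would give poor facial selectivity or the syn diol.
- Fallback: it sets out from 25 and reverses the logic. A Narasaka–Prasad reduction (Et2BOMe, NaBH4, THF/MeOH, −78 °C) through the O8/O10 boron chelate should give the syn 8β-alcohol F3. A Mitsunobu esterification of F3 with tiglic acid 28 (PPh3, DIAD, toluene) installs the ester with inversion at C8.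
- Rejoining: the route is rejoined at 30.

**Risk 3, step 6.**
- What may go wrong: C-alkylation at the crowded tetrasubstituted enolate carbon may be slow. That would leave room for proton transfer from the acidic α-bromo amide, for migration of silicon between the two oxygens of the enediolate, or for competing γ-deprotonation.
- Fallback: it sets out from 8 and brings in C9–C10 at the ester level with a smaller and more reactive electrophile. The enolate is alkylated with methyl bromoacetate to the methyl ester F4. F4 is then converted into the amide with ClMgN(OMe)Me, made from MeNH(OMe)·HCl and i-PrMgCl in THF at −20 °C.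
- Rejoining: the route is rejoined at 11.

Further compounds
F1 | step 16 | 10-O-triethylsilyl ether of diol 23 | C[C@@]1(O[Si](CC)(CC)CC)C[C@]2(O)[C@@H](C(=C)CO[Si](C)(C)C(C)(C)C)[C@@H](O[Si](C)(C)C(C)(C)C)C=C(C)[C@]2(O)C=C1
F2 | step 16 | 10-O-triethylsilyl ether of diketone 25 | C=C(CO[Si](C)(C)C(C)(C)C)[C@H]1[C@@H](O[Si](C)(C)C(C)(C)C)/C=C(/C)C(=O)/C=C\[C@](C)(O[Si](CC)(CC)CC)CC1=O
F3 | step 17 | 8β-alcohol (C8 epimer of 27, syn to 10β-OH) | C=C(CO[Si](C)(C)C(C)(C)C)[C@H]1[C@@H](O[Si](C)(C)C(C)(C)C)/C=C(/C)C(=O)/C=C\[C@](C)(O)C[C@@H]1O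
F4 | step 6 | C8-quaternary keto methyl ester (8α-OTBS, C9 β) | CC1=CC[C@@H]([C@@](O[Si](C)(C)C(C)(C)C)(CC(=O)OC)C1=O)C(=C)CO[Si](C)(C)C(C)(C)C
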